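**Retrosynthetic overview**

1. Numbering: ring C1 (C=O), C2 (allyl), C3 (H), C4 (quaternary, OMe), C5 (OMe), C6 (H). Chain: C8 (CH–CH3) on C4, then C7 (CH–OAc, aryl).
2. Feature: read from the C4 oxygen, the ring atoms O–C4–C5(OMe)=C6–C1(=O) of the cyclohexadienone are those of a 5,5-disubstituted methyl tetronate. Only the partner of that oxygen differs: CH3 in the target, C1 in the lactone.
3. Key disconnection C1–C2: a C2 vinyllithium held cis to C4 acylates itself on the tetronate carbonyl. The five-membered lactone (ring made first) is given up for the six-membered carbocycle (ring made second), and the released C4 alkoxide is methylated.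
4. Tetronate: the C4–C5 bond comes from chelation-controlled addition of β-lithiated methyl 3-methoxyacrylate to a Z-β-iodo dienone. That ketone comes from hydroiodination of a skipped enynone made from a Weinreb amide and pent-1-en-4-yne.
5. C7 and C8 come from an Evans syn aldol of veratraldehyde. The end game is release of C7–OH and acetylation.

Key step: step 7

Abbreviations: TOM = (triisopropylsiloxy)methyl, CH2OSi(i-Pr)3. Ar = 3,4-dimethoxyphenyl.

Remark on the C7 protecting group: C7–O is itself a 3,4-dimethoxybenzylic ether. It is oxidised (DDQ, cerium ammonium nitrate) and ionised (acid) more easily than a PMB ether, so no benzyl-type group is used. The TOM acetal still chelates through its inner oxygen, resists organolithiums and leaves with buffered fluoride.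

Remark on the vinyl iodide: iodine enters as iodide at the ynone stage. Electrophilic iodine on a late vinylsilane would have to compete with the veratryl ring, the tetronate C6–H and the terminal alkene.

Assumption: (R)-4-benzyl-3-propionyloxazolidin-2-one, pent-1-en-4-yne and TOM-Cl are taken as catalogue compounds.

**Route**

Step 1
Reactants: 1 (R)-4-benzyl-3-propionyloxazolidin-2-one; 2 veratraldehyde (3,4-dimethoxybenzaldehyde)
Product: 5 (R)-4-benzyl-3-[(2R,3R)-3-(3,4-dimethoxyphenyl)-3-hydroxy-2-methylpropanoyl]oxazolidin-2-one, via Z-dibutylboron enolate 3 (not isolated), via dibutylboron aldolate 4 (not isolated)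
Conditions: Bu2BOTf, Et3N, CH2Cl2, 0 °C; 2, −78 → 0 °C; then pH 7 buffer, MeOH, 30% H2O2, 0 °C
Reagents that add atoms: none
Why: Evans syn aldol reaction, in which the Z-boron enolate reacts through a Zimmerman–Traxler chair whose open face is fixed by the (R)-benzyl auxiliary, so that C8 and C7 are set together as the 2R,3R syn pair.

Step 2
Reactants: 5 aldol adduct
Product: 6 (2R,3R)-3-(3,4-dimethoxyphenyl)-3-hydroxy-N-methoxy-N,2-dimethylpropanamide
Conditions: MeONHMe·HCl, AlMe3, CH2Cl2, −10 °C → rt; aq. potassium sodium tartrate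
Reagents that add atoms: N,O-dimethylhydroxylamine hydrochloride, CNOC.Cl
Why: Weinreb transamidation with the aluminium amide, assisted by the free β-hydroxyl, exchanges the auxiliary for the N-methoxy-N-methylamide without touching C7 or C8.

Step 3
Reactants: 6 hydroxy Weinreb amide
Product: 7 (2R,3R)-3-(3,4-dimethoxyphenyl)-N-methoxy-N,2-dimethyl-3-(TOM-oxy)propanamide
Conditions: TOM-Cl, i-Pr2NEt, Bu4NI (cat.), CH2Cl2, 0 → 35 °C
Reagents that add atoms: (triisopropylsiloxy)methyl chloride (TOM-Cl), ClCO[Si](C(C)C)(C(C)C)C(C)C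
Why: O-alkylation with an alkoxymethyl chloride under amine base (the MOM/SEM type of protection) proceeds with retention at C7 and gives a formaldehyde acetal that can chelate, tolerates organolithiums and is later removed by fluoride.

Step 4
Reactants: 7 TOM-protected Weinreb amide; 8 pent-1-en-4-yne
Product: 11 (1R,2R)-1-(3,4-dimethoxyphenyl)-2-methyl-1-(TOM-oxy)oct-7-en-4-yn-3-one, via lithium acetylide 9 (not isolated), via tetrahedral lithium adduct 10 (not isolated)
Conditions: 8, n-BuLi, THF, −78 °C; then 7, −78 → −20 °C; AcOH in THF at −78 °C, then water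
Reagents that add atoms: none
Why: Weinreb ketone synthesis, in which the acetylide adds once, the chelated tetrahedral adduct survives until the cold acidic quench, and that quench keeps base and the liberated amine away from the isomerisable skipped enynone.

Step 5
Reactants: 11 skipped enynone
Product: 12 (1R,2R,4Z)-1-(3,4-dimethoxyphenyl)-5-iodo-2-methyl-1-(TOM-oxy)octa-4,7-dien-3-one
Conditions: NaI, AcOH, MeCN, 0 °C → rt, dark
Reagents that add atoms: sodium iodide, [Na+].[I-]
Why: Conjugate hydroiodination of an ynone, in which iodide adds to C2 and the allenol is protonated at C3 anti to it, gives the kinetic Z-β-iodoenone (iodine cis to C4) from a nucleophilic iodine source that leaves the arene and the terminal alkene alone.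

Step 6
Reactants: 12 Z-β-iodo dienone; 13 methyl (E)-3-methoxyacrylate
Product: 16 (5S)-5-[(1R,2R)-1-(3,4-dimethoxyphenyl)-1-(TOM-oxy)propan-2-yl]-5-[(1Z)-2-iodopenta-1,4-dien-1-yl]-4-methoxyfuran-2(5H)-one, via β-lithiated methoxyacrylate 14 (not isolated), via acyclic lithium alkoxide 15 (not isolated)
Conditions: 13, LiN(i-Pr)2, THF, −95 °C; cannulated into 12 precomplexed with MgBr2·OEt2 in CH2Cl2, −78 °C; → 0 °C; aq. NH4Cl
Reagents that add atoms: none
Why: Tetronate synthesis by 1,2-addition of a β-lithiated 3-methoxyacrylate to a ketone followed by lactonisation, run under Cram-chelate control: MgBr2 ties the C4 carbonyl and the inner C7 acetal oxygen into a six-membered chelate that carries the C8 methyl and the aryl group on one face, so the nucleophile enters from the other face and sets C4 (anti-Felkin sense, descriptor S in 16).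

Step 7
Reactants: 16 iodo dienyl tetronate; 17 iodomethane
Product: 21 (4R)-2-allyl-4-[(1R,2R)-1-(3,4-dimethoxyphenyl)-1-(TOM-oxy)propan-2-yl]-4,5-dimethoxycyclohexa-2,5-dien-1-one, via C2 vinyllithium 18 (not isolated), via 1-oxido-7-oxanorbornadiene 19 (not isolated), via C4 lithium alkoxide 20 (not isolated)
Conditions: t-BuLi (2.1 equiv), THF/Et2O/pentane 4:1:1, 0.01 M, −100 → −78 °C (→ −40 °C if needed); then 17 (excess), DMPU, −78 → 0 °C
Reagents that add atoms: iodomethane (17), CI
Why: Proposed new method: iodine–lithium exchange at C2 should be much faster than addition of t-BuLi to a vinylogous carbonate, and the second equivalent destroys t-BuI, so vinyllithium 18 should form with its Z geometry retained. Because the carbanion is held cis to C4 it lies over one face of the lactone and adds to C1 in a 6-exo-trig closure that makes the C1–C2 bond and the carbocycle, giving the bicyclic alkoxide 19, whose transient C1 bridgehead is dictated by C4. Electron push from the oxido group and release of the bicyclic strain then break the C1–O bridge bond, so C1 becomes the dienone carbonyl and the former lactone oxygen becomes the C4 alkoxide 20; the net trade of a vinyl anion for an alkoxide makes the sequence irreversible. DMPU loosens the lithium alkoxide enough for SN2 methylation by iodomethane. The closest known reaction types are the Parham cycloacylation (halogen–lithium exchange, then attack on an internal ester or lactone) and the opening of 1-oxygenated 7-oxanorbornadienes to 4-hydroxycyclohexadienones, and what is new is their combination on a tetronate. No lasting stereocentre is created and no bond to C4 breaks, so C4 keeps its configuration (S becomes R only because iodine leaves C2), while the needed selectivity, intramolecular acylation ahead of proton transfer or intermolecular addition, rests on the Z geometry, high dilution and low temperature.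

Step 8
Reactants: 21 TOM-protected dienone
Product: 23 (4R)-2-allyl-4-[(1R,2R)-1-(3,4-dimethoxyphenyl)-1-hydroxypropan-2-yl]-4,5-dimethoxycyclohexa-2,5-dien-1-one, via C7 formaldehyde hemiacetal 22 (not isolated)
Conditions: Bu4NF/AcOH (1:1), THF, 0 °C → rt; pH 7 phosphate buffer
Reagents that add atoms: none
Why: Fluoride-induced desilylation of the siloxymethyl acetal gives a hemiacetal that sheds formaldehyde at neutral pH, so C7–OH is freed with retention and without the acid, strong base or oxidant that would endanger the dienone, its enol ether or the benzylic centre.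

Step 9
Reactants: 23 C7 alcohol
Product: 24 (1R,2R)-1-(3,4-dimethoxyphenyl)-2-[(1R)-3-allyl-1,6-dimethoxy-4-oxocyclohexa-2,5-dien-1-yl]propyl acetate (CNP0159267.1)
Conditions: Ac2O, pyridine, DMAP (cat.), CH2Cl2, 0 °C → rt
Reagents that add atoms: acetic anhydride, CC(=O)OC(C)=O
Why: DMAP-catalysed acyl transfer acetylates the only free hydroxyl with retention at C7 and completes the target.

**Compound list**

1 | (R)-4-benzyl-3-propionyloxazolidin-2-one | CCC(=O)N1[C@H](Cc2ccccc2)COC1=O | starting material
2 | veratraldehyde | COc1ccc(C=O)cc1OC | starting material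
3 | Z-dibutylboron enolate of 1 (formed in the flask) | C/C=C(\OB(CCCC)CCCC)N1[C@H](Cc2ccccc2)COC1=O | intermediate
4 | dibutylboron aldolate of 5 (formed in the flask) | O=C(N1[C@H](Cc2ccccc2)COC1=O)[C@H](C)[C@@H](OB(CCCC)CCCC)c1ccc(OC)c(OC)c1 | intermediate
5 | (R)-4-benzyl-3-[(2R,3R)-3-(3,4-dimethoxyphenyl)-3-hydroxy-2-methylpropanoyl]oxazolidin-2-one | O=C(N1[C@H](Cc2ccccc2)COC1=O)[C@H](C)[C@@H](O)c1ccc(OC)c(OC)c1 | intermediate
6 | (2R,3R)-3-(3,4-dimethoxyphenyl)-3-hydroxy-N-methoxy-N,2-dimethylpropanamide | CON(C)C(=O)[C@H](C)[C@@H](O)c1ccc(OC)c(OC)c1 | intermediate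
7 | (2R,3R)-3-(3,4-dimethoxyphenyl)-N-methoxy-N,2-dimethyl-3-(TOM-oxy)propanamide | CON(C)C(=O)[C@H](C)[C@@H](OCO[Si](C(C)C)(C(C)C)C(C)C)c1ccc(OC)c(OC)c1 | intermediate
8 | pent-1-en-4-yne | C=CCC#C | starting material
9 | lithium pent-4-en-1-yn-1-ide (formed in the flask) | [Li]C#CCC=C | intermediate
10 | tetrahedral lithium adduct of 9 to 7, new centre undefined (formed in the flask) | C=CCC#CC(O[Li])(N(C)OC)[C@H](C)[C@@H](OCO[Si](C(C)C)(C(C)C)C(C)C)c1ccc(OC)c(OC)c1 | intermediate
11 | (1R,2R)-1-(3,4-dimethoxyphenyl)-2-methyl-1-(TOM-oxy)oct-7-en-4-yn-3-one | C=CCC#CC(=O)[C@H](C)[C@@H](OCO[Si](C(C)C)(C(C)C)C(C)C)c1ccc(OC)c(OC)c1 | intermediate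
12 | (1R,2R,4Z)-1-(3,4-dimethoxyphenyl)-5-iodo-2-methyl-1-(TOM-oxy)octa-4,7-dien-3-one | C=CC/C(I)=C/C(=O)[C@H](C)[C@@H](OCO[Si](C(C)C)(C(C)C)C(C)C)c1ccc(OC)c(OC)c1 | intermediate
13 | methyl (E)-3-methoxyacrylate | CO/C=C/C(=O)OC | starting material
14 | methyl 3-lithio-3-methoxyacrylate, lithium cis to the ester (formed in the flask) | CO/C([Li])=C/C(=O)OC | intermediate
15 | acyclic C4 lithium alkoxide, C4 cis to the ester across C5=C6 (formed in the flask) | C=CC/C(I)=C/[C@@](O[Li])([C@H](C)[C@@H](OCO[Si](C(C)C)(C(C)C)C(C)C)c1ccc(OC)c(OC)c1)/C(OC)=C\C(=O)OC | intermediate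
16 | (5S)-5-[(1R,2R)-1-(3,4-dimethoxyphenyl)-1-(TOM-oxy)propan-2-yl]-5-[(1Z)-2-iodopenta-1,4-dien-1-yl]-4-methoxyfuran-2(5H)-one | C=CC/C(I)=C/[C@]1([C@H](C)[C@@H](OCO[Si](C(C)C)(C(C)C)C(C)C)c2ccc(OC)c(OC)c2)OC(=O)C=C1OC | intermediate
17 | iodomethane | CI | starting material
18 | C2 vinyllithium from 16, lithium cis to C4 (formed in the flask) | C=CC/C([Li])=C/[C@]1([C@H](C)[C@@H](OCO[Si](C(C)C)(C(C)C)C(C)C)c2ccc(OC)c(OC)c2)OC(=O)C=C1OC | intermediate
19 | lithium 1-oxido-7-oxabicyclo[2.2.1]hepta-2,5-diene, bridgeheads C1 and C4, bridges C2=C3, C5=C6 and O (formed in the flask) | C=CCC1=C[C@]2([C@H](C)[C@@H](OCO[Si](C(C)C)(C(C)C)C(C)C)c3ccc(OC)c(OC)c3)O[C@@]1(O[Li])C=C2OC | intermediate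
20 | C4 lithium alkoxide of the cyclohexadienone (formed in the flask) | C=CCC1=C[C@@](O[Li])([C@H](C)[C@@H](OCO[Si](C(C)C)(C(C)C)C(C)C)c2ccc(OC)c(OC)c2)C(OC)=CC1=O | intermediate
21 | (4R)-2-allyl-4-[(1R,2R)-1-(3,4-dimethoxyphenyl)-1-(TOM-oxy)propan-2-yl]-4,5-dimethoxycyclohexa-2,5-dien-1-one | C=CCC1=C[C@@](OC)([C@H](C)[C@@H](OCO[Si](C(C)C)(C(C)C)C(C)C)c2ccc(OC)c(OC)c2)C(OC)=CC1=O | intermediate
22 | C7 hydroxymethyl (formaldehyde) hemiacetal of 23 (formed in the flask) | C=CCC1=C[C@@](OC)([C@H](C)[C@@H](OCO)c2ccc(OC)c(OC)c2)C(OC)=CC1=O | intermediate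
23 | (4R)-2-allyl-4-[(1R,2R)-1-(3,4-dimethoxyphenyl)-1-hydroxypropan-2-yl]-4,5-dimethoxycyclohexa-2,5-dien-1-one | C=CCC1=C[C@@](OC)([C@H](C)[C@@H](O)c2ccc(OC)c(OC)c2)C(OC)=CC1=O | intermediate
24 | (1R,2R)-1-(3,4-dimethoxyphenyl)-2-[(1R)-3-allyl-1,6-dimethoxy-4-oxocyclohexa-2,5-dien-1-yl]propyl acetate | C=CCC1=C[C@@](OC)([C@H](C)[C@@H](OC(C)=O)c2ccc(OC)c(OC)c2)C(OC)=CC1=O | target

**Step count**

Total step count: 9. Longest linear sequence: 9 steps (1 or 2 to 24).

**Steps most likely to fail**

Step 7 (key step). Several things may go wrong.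
- The flat lactone has to fold about the C1···C4 axis before C2 can reach C1, and the adduct carries the full strain of a 7-oxanorbornadiene, so the closure may be slow.
- The waiting vinyllithium can then be lost by proton transfer from C6–H or from the doubly allylic CH2 of a second molecule, or by intermolecular addition.
- Incomplete methylation of the hindered lithium alkoxide is a lesser concern.

The fallback uses known chemistry, sets out from 16 and comes back at 21. i-Bu2AlH in CH2Cl2 at −78 °C reduces the tetronate carbonyl to the lactol F1. Under Nozaki–Hiyama–Kishi conditions (CrCl2, catalytic NiCl2, DMF/THF, rt) the vinyl iodide becomes a vinylchromium species. This adds to the open hydroxy-enal form of the lactol and closes the unstrained six-membered ring, giving the cyclohexa-2,5-diene-1,4-diol F2. MnO2 in CH2Cl2 oxidises the secondary, doubly allylic C1 alcohol to the p-quinol F3, which is also what a protic quench of 20 would give. NaH and iodomethane in THF at 0 °C then methylate C4–OH to reach 21. C4 is untouched throughout.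

Step 6. Three things may go wrong.
- The nucleophile may deprotonate the iodo dienone at its doubly allylic CH2 or at C8, the latter followed by β-elimination of the C7 oxygen.
- Addition to the hindered carbonyl may be slow.
- Part of the reaction may leak through the unchelated Felkin–Anh pathway once THF competes for magnesium, with poor facial selectivity as the result.

The fallback sets out from 11 and comes back at 16. The lithiated acrylate 14 is added to the MgBr2·OEt2 chelate of the slimmer and more electrophilic ynone 11, giving the alkynyl tetronate F4. Trans-hydrosilylation with Et3SiH and catalytic [Cp*Ru(MeCN)3]PF6 in CH2Cl2 then places silicon on C2, away from the oxygenated quaternary carbon and cis to C4, giving the Z-vinylsilane F5. Brief iododesilylation with N-iodosuccinimide and 2,6-lutidine in (CF3)2CHOH at 0 °C, with retention, gives 16. Short contact time is needed there to spare the veratryl ring.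

Step 5. The Z geometry may erode by reversible iodide addition–elimination. The terminal double bond may drift into conjugation in the acidic medium, and 11 itself may already suffer prototropic isomerisation.

The fallback sets out from 7 and comes back at 12, bypassing 11.
- i-Bu2AlH in THF at −78 °C reduces the Weinreb amide to the aldehyde F6.
- Acetylide 9 adds to it to give the propargylic alcohol F7, whose carbinol epimers are of no consequence.
- Alkoxide-directed trans-hydroalumination with NaAlH2(OCH2CH2OMe)2 in THF proceeds through a five-membered oxa-aluminacycle. Iodine at −78 °C then gives the Z-γ-iodo allylic alcohol F8.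
- Dess–Martin periodinane with NaHCO3 oxidises F8 to 12.

**Further compounds**

F1 | step 7 | lactol from 16, (5S)-2,5-dihydrofuran-2-ol, anomers | C=CC/C(I)=C/[C@]1([C@H](C)[C@@H](OCO[Si](C(C)C)(C(C)C)C(C)C)c2ccc(OC)c(OC)c2)OC(O)C=C1OC
F2 | step 7 | (4R)-2-allyl-4-[(1R,2R)-1-Ar-1-(TOM-oxy)propan-2-yl]-5-methoxycyclohexa-2,5-diene-1,4-diol, C1 epimers | C=CCC1=C[C@@](O)([C@H](C)[C@@H](OCO[Si](C(C)C)(C(C)C)C(C)C)c2ccc(OC)c(OC)c2)C(OC)=CC1O
F3 | step 7 | (4R)-2-allyl-4-hydroxy-4-[(1R,2R)-1-Ar-1-(TOM-oxy)propan-2-yl]-5-methoxycyclohexa-2,5-dien-1-one (p-quinol) | C=CCC1=C[C@@](O)([C@H](C)[C@@H](OCO[Si](C(C)C)(C(C)C)C(C)C)c2ccc(OC)c(OC)c2)C(OC)=CC1=O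
F4 | step 6 | (5S)-4-methoxy-5-(pent-4-en-1-yn-1-yl)-5-[(1R,2R)-1-Ar-1-(TOM-oxy)propan-2-yl]furan-2(5H)-one | C=CCC#C[C@]1([C@H](C)[C@@H](OCO[Si](C(C)C)(C(C)C)C(C)C)c2ccc(OC)c(OC)c2)OC(=O)C=C1OC
F5 | step 6 | (5S)-4-methoxy-5-[(1Z)-2-(triethylsilyl)penta-1,4-dien-1-yl]-5-[(1R,2R)-1-Ar-1-(TOM-oxy)propan-2-yl]furan-2(5H)-one | C=CC/C([Si](CC)(CC)CC)=C/[C@]1([C@H](C)[C@@H](OCO[Si](C(C)C)(C(C)C)C(C)C)c2ccc(OC)c(OC)c2)OC(=O)C=C1OC
F6 | step 5 | (2R,3R)-3-(3,4-dimethoxyphenyl)-2-methyl-3-(TOM-oxy)propanal | O=C[C@H](C)[C@@H](OCO[Si](C(C)C)(C(C)C)C(C)C)c1ccc(OC)c(OC)c1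
F7 | step 5 | 1-(3,4-dimethoxyphenyl)-2-methyl-1-(TOM-oxy)oct-7-en-4-yn-3-ol, C7 and C8 as in 7, carbinol epimers | C=CCC#CC(O)[C@H](C)[C@@H](OCO[Si](C(C)C)(C(C)C)C(C)C)c1ccc(OC)c(OC)c1
F8 | step 5 | (4Z)-1-(3,4-dimethoxyphenyl)-5-iodo-2-methyl-1-(TOM-oxy)octa-4,7-dien-3-ol, C7 and C8 as in 7, carbinol epimers | C=CC/C(I)=C/C(O)[C@H](C)[C@@H](OCO[Si](C(C)C)(C(C)C)C(C)C)c1ccc(OC)c(OC)c1
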